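Enabling feature: ring A of the acacetin half (C4a''–C8a'') is a phloroglucinol oxygenated at C5'', C7'' and C8a''. Its C8'' is bonded to C6 of the apigenin half, so C8'' can begin as a benzylic CH2 on apigenin C6.
Cuts, in order: the five O–benzyl bonds; O1''–C2'' and C2''–C3'' of the acacetin pyranone; the acetyl bond C4''–C4a''; then C8''–C7'', which unfolds ring A into a 6-aryl-3,5-dioxohexanoate. The chain is cut at its C4–C5 bond (acetoacetate + arylacetaldehyde), and the aldehyde goes back to a 6-allyl group and an O5-allyl ether.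
Forward: the three apigenin rings are bought. The allyl group moves from O5 to C6, is cut to the aldehyde and extended to the triketide ester. Acacetin ring A closes next and its pyranone ring last; its ring B arrives with 4-methoxybenzoyl chloride.
Stereochemistry: the target has no stereocentre and no descriptor on the 6,8''-axis, so none is set. The sp3 centres that arise on the way are racemic and vanish again.

Key step: step 8

Assumption: the SMILES leaves the hindered 6,8''-biaryl axis undefined, so material racemic about this axis is taken as the goal.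
Locants: unprimed and single-primed locants belong to the apigenin half, double- and triple-primed ones to the acacetin half. The hexanoate chain is numbered from the ester carbon (C1) to the benzylic carbon (C6).

Step 1
Reactants: 1 apigenin
Product: 2 7,4'-di-O-benzylapigenin
Conditions: BnBr (2.1 equiv), K2CO3, DMF, rt
Reagents that add atoms: benzyl bromide, BrCc1ccccc1
Why: Williamson etherification takes the two acidic, unchelated phenols (O7 and O4'), whereas the 5-OH is held in a hydrogen bond to the C4 carbonyl and should stay free at room temperature.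

Step 2
Reactants: 2 7,4'-di-O-benzylapigenin; 3 allyl bromide
Product: 4 5-O-allyl-7,4'-di-O-benzylapigenin
Conditions: K2CO3, DMF, 60 °C
Reagents that add atoms: none
Why: Williamson etherification of the one remaining phenol, whose chelation is overcome by heat in a dipolar aprotic solvent, as is routine for 5-hydroxyflavones.

Step 3
Reactants: 4 5-O-allyl-7,4'-di-O-benzylapigenin
Product: 6 6-allyl-7,4'-di-O-benzylapigenin, via dienone 5 (not isolated)
Conditions: PhNEt2, 200 °C, sealed tube, Ar
Reagents that add atoms: none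
Why: In this aromatic Claisen rearrangement one of the two positions ortho to O5 is the ring-fusion carbon C4a, so the [3,3] shift can place the allyl group only on C6, and dienone 5 (racemic at C6) carries a hydrogen there and should tautomerise to the phenol before a Cope shift towards C8 can follow.

Step 4
Reactants: 6 6-allyl-7,4'-di-O-benzylapigenin
Product: 7 6-allyl-5,7,4'-tri-O-benzylapigenin
Conditions: BnBr, K2CO3, n-Bu4NI (cat.), DMF, 70 °C
Reagents that add atoms: benzyl bromide, BrCc1ccccc1
Why: Williamson etherification under forcing conditions caps the chelated and flanked 5-OH, which stops this phenol from later cyclising onto the side-chain carbonyl groups and leaves the pyranone ring only one way to reclose.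

Step 5
Reactants: 7 6-allyl-5,7,4'-tri-O-benzylapigenin
Product: 9 (5,7,4'-tri-O-benzylapigenin-6-yl)acetaldehyde, via diol 8 (not isolated)
Conditions: OsO4 (2 mol %), NaIO4 (4 equiv), 2,6-lutidine, dioxane–H2O (3:1), rt
Reagents that add atoms: OsO4, O=[Os](=O)(=O)=O (oxygen carrier); NaIO4, [Na+].[O-]I(=O)(=O)=O (terminal oxygen source)
Why: Lemieux–Johnson cleavage attacks the terminal alkene, the only unhindered and electron-rich C=C bond, while the C2=C3 bond is a trisubstituted vinylogous ester inert to OsO4 at room temperature, and the racemic carbinol centre of diol 8 is lost on glycol cleavage.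

Step 6
Reactants: 9 (5,7,4'-tri-O-benzylapigenin-6-yl)acetaldehyde; 10 methyl acetoacetate
Product: 12 methyl 5-hydroxy-3-oxo-6-(5,7,4'-tri-O-benzylapigenin-6-yl)hexanoate (racemic), via acetoacetate dianion 11 (not isolated)
Conditions: 10 (1.6 equiv), NaH, THF, 0 °C; n-BuLi, 0 °C; then 9, −78 °C; AcOH, −78 °C
Reagents that add atoms: none
Why: Aldol addition of a β-keto ester 1,3-dianion through its terminal carbon is fast at −78 °C, also with arylacetaldehydes, and should outrun both enolisation and attack on the flavone, the cold acidic quench forestalls lactonisation, and the new carbinol centre at C5 forms without control and is erased in step 7.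

Step 7
Reactants: 12 methyl 5-hydroxy-3-oxo-6-(5,7,4'-tri-O-benzylapigenin-6-yl)hexanoate
Product: 13 methyl 6-[5,7-bis(benzyloxy)-2-(4-benzyloxyphenyl)-4-oxochromen-6-yl]-3,5-dioxohexanoate
Conditions: IBX (2.5 equiv), EtOAc, 75 °C
Reagents that add atoms: none
Why: IBX oxidation of a β-hydroxy ketone to the β-diketone runs without base, so dehydration to the enone is avoided, and the suspension in ethyl acetate leaves benzyl ethers and the flavone alone.

Step 8
Reactants: 13 methyl 6-[5,7-bis(benzyloxy)-2-(4-benzyloxyphenyl)-4-oxochromen-6-yl]-3,5-dioxohexanoate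
Product: 15 6-(2,4,6-trihydroxyphenyl)-5,7,4'-tri-O-benzylapigenin, via cyclohexanetrione 14 (not isolated)
Conditions: LiN(SiMe3)2 (3.2 equiv), THF, Ar, −78 °C → 60 °C; then 1 M HCl
Reagents that add atoms: none
Why: Two equivalents of LiN(SiMe3)2 take 13 to its dianions, and the HN(SiMe3)2 formed lets the 2,4- and the 4,6-dianion exchange protons; only the latter, with charge on the benzylic carbon C6 next to the C5 ketone, can reach the ester carbonyl C1, adds to it and expels methoxide to give trione 14, whose immediate enolisation to the phenolate of 15 makes the closure irreversible and drains the equilibrium. The closest known reactions are the intramolecular Claisen condensation of 3,5-dioxoalkanoates to phloroglucinols and that of 6-aryl-5-oxohexanoates bearing two ortho substituents to 2-arylcyclohexane-1,3-diones. The single ring formed, ring A of the acacetin half, closes through the C6–C1 bond (later C8''–C7'') in the 6-(enolendo)-exo-trig mode, which is allowed for six-membered rings. No stereocentre arises, and the new biaryl axis needs no control. The selectivity required is acylation on carbon and not on the C5 enolate oxygen: lithium holds the enolate oxygens in an aprotic medium, and a 4-hydroxy-2-pyranone formed by O-attack would be reopened by the liberated methoxide whereas the aromatic product cannot revert. The flavone should survive because the base is not nucleophilic, and because O5 is benzylated a pyranone ring opened at C2 by methoxide can only close back to the same flavone on the acidic work-up.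

Step 9
Reactants: 15 6-(2,4,6-trihydroxyphenyl)-5,7,4'-tri-O-benzylapigenin; 16 acetic anhydride
Product: 17 6-(3-acetyl-2,4,6-trihydroxyphenyl)-5,7,4'-tri-O-benzylapigenin
Conditions: Ac2O (1.1 equiv), BF3·OEt2 (3 equiv), dioxane, 0 °C → rt; H2O
Reagents that add atoms: none
Why: Friedel–Crafts C-acetylation, as in the preparation of phloracetophenone, strikes the free phloroglucinol ring as by far the most nucleophilic arene, its two open positions are equivalent by symmetry, the first acyl group deactivates the ring towards a second, and aryl benzyl ethers next to a carbonyl group are known to tolerate BF3·OEt2 up to room temperature.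

Step 10
Reactants: 17 6-(3-acetyl-2,4,6-trihydroxyphenyl)-5,7,4'-tri-O-benzylapigenin
Product: 18 6-(3-acetyl-4,6-dibenzyloxy-2-hydroxyphenyl)-5,7,4'-tri-O-benzylapigenin
Conditions: BnBr (2.1 equiv), K2CO3, DMF, rt → 40 °C
Reagents that add atoms: benzyl bromide, BrCc1ccccc1
Why: Williamson etherification guided by chelation and shielding, as known for 3-substituted phloracetophenones, should alkylate the hydroxyl para to the acetyl group and the ortho hydroxyl that has a free CH neighbour, while the hydroxyl between the acetyl group and the biaryl axis is hydrogen-bonded to the ketone, blocked on both sides and stays free.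

Step 11
Reactants: 18 6-(3-acetyl-4,6-dibenzyloxy-2-hydroxyphenyl)-5,7,4'-tri-O-benzylapigenin; 19 4-methoxybenzoyl chloride
Product: 20 6-{4,6-dibenzyloxy-2-hydroxy-3-[3-(4-methoxyphenyl)-3-oxopropanoyl]phenyl}-5,7,4'-tri-O-benzylapigenin
Conditions: LiN(SiMe3)2 (4 equiv), THF, −78 → −10 °C; 19 (1.05 equiv), −78 °C → rt; 1 M HCl
Reagents that add atoms: none
Why: Claisen-type C-aroylation of the lithium phenoxide–enolate dianion, the one-flask form of the Baker–Venkataraman route to o-hydroxydibenzoylmethanes, joins the acetyl carbon to the aroyl carbon directly, needs no esterification of the crowded phenol, and uses a base too weak and too bulky to harm the flavone already present.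

Step 12
Reactants: 20 6-{4,6-dibenzyloxy-2-hydroxy-3-[3-(4-methoxyphenyl)-3-oxopropanoyl]phenyl}-5,7,4'-tri-O-benzylapigenin
Product: 21 5,7,4',5'',7''-penta-O-benzyl-4'''-O-methylagathisflavone
Conditions: NaOAc, AcOH, 110 °C
Reagents that add atoms: none
Why: Cyclodehydration of the o-hydroxy-1,3-diketone, the closing stage of the Baker–Venkataraman flavone synthesis, can use only the single free phenol beside the axis, so the O1''–C2'' bond fixes the 8''-linkage, and the buffered acid leaves the benzyl ethers in place.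

Step 13
Reactants: 21 5,7,4',5'',7''-penta-O-benzyl-4'''-O-methylagathisflavone
Product: 22 4'''-O-methylagathisflavone (target)
Conditions: H2 (1 atm), 10% Pd/C, THF–MeOH, rt
Reagents that add atoms: none
Why: Catalytic hydrogenolysis removes all five benzyl ethers while the aryl methyl ether and both pyranone C=C bonds are inert at one atmosphere, and the neutral medium excludes a Wessely–Moser ring opening and reclosure that would move the linkage from C8'' to C6''.

Compound list
1 | apigenin | O=c1cc(-c2ccc(O)cc2)oc2cc(O)cc(O)c12 | starting material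
2 | 7,4'-di-O-benzylapigenin | O=c1cc(-c2ccc(OCc3ccccc3)cc2)oc2cc(OCc3ccccc3)cc(O)c12 | intermediate
3 | allyl bromide | C=CCBr | starting material
4 | 5-O-allyl-7,4'-di-O-benzylapigenin | C=CCOc1cc(OCc2ccccc2)cc2oc(-c3ccc(OCc4ccccc4)cc3)cc(=O)c12 | intermediate
5 | 6-allyl-7-benzyloxy-2-(4-benzyloxyphenyl)-6H-chromene-4,5-dione (racemic dienone, not isolated) | C=CCC1C(=O)C2=C(C=C1OCc1ccccc1)OC(c1ccc(OCc3ccccc3)cc1)=CC2=O | intermediate
6 | 6-allyl-7,4'-di-O-benzylapigenin (5-OH free) | C=CCc1c(OCc2ccccc2)cc2oc(-c3ccc(OCc4ccccc4)cc3)cc(=O)c2c1O | intermediate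
7 | 6-allyl-5,7,4'-tri-O-benzylapigenin | C=CCc1c(OCc2ccccc2)cc2oc(-c3ccc(OCc4ccccc4)cc3)cc(=O)c2c1OCc1ccccc1 | intermediate
8 | 6-(2,3-dihydroxypropyl)-5,7,4'-tri-O-benzylapigenin (racemic, not isolated) | OCC(O)Cc1c(OCc2ccccc2)cc2oc(-c3ccc(OCc4ccccc4)cc3)cc(=O)c2c1OCc1ccccc1 | intermediate
9 | (5,7,4'-tri-O-benzylapigenin-6-yl)acetaldehyde | O=CCc1c(OCc2ccccc2)cc2oc(-c3ccc(OCc4ccccc4)cc3)cc(=O)c2c1OCc1ccccc1 | intermediate
10 | methyl acetoacetate | COC(=O)CC(C)=O | starting material
11 | sodium lithium 1,3-dianion of methyl acetoacetate (not isolated) | [Na+].[Li+].COC([O-])=CC([O-])=C | intermediate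
12 | methyl 5-hydroxy-3-oxo-6-(5,7,4'-tri-O-benzylapigenin-6-yl)hexanoate (racemic) | COC(=O)CC(=O)CC(O)Cc1c(OCc2ccccc2)cc2oc(-c3ccc(OCc4ccccc4)cc3)cc(=O)c2c1OCc1ccccc1 | intermediate
13 | methyl 6-[5,7-bis(benzyloxy)-2-(4-benzyloxyphenyl)-4-oxochromen-6-yl]-3,5-dioxohexanoate | COC(=O)CC(=O)CC(=O)Cc1c(OCc2ccccc2)cc2oc(-c3ccc(OCc4ccccc4)cc3)cc(=O)c2c1OCc1ccccc1 | intermediate
14 | 2-(5,7,4'-tri-O-benzylapigenin-6-yl)cyclohexane-1,3,5-trione (not isolated) | O=C1CC(=O)C(c2c(OCc3ccccc3)cc3oc(-c4ccc(OCc5ccccc5)cc4)cc(=O)c3c2OCc2ccccc2)C(=O)C1 | intermediate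
15 | 6-(2,4,6-trihydroxyphenyl)-5,7,4'-tri-O-benzylapigenin | Oc1cc(O)c(-c2c(OCc3ccccc3)cc3oc(-c4ccc(OCc5ccccc5)cc4)cc(=O)c3c2OCc2ccccc2)c(O)c1 | intermediate
16 | acetic anhydride | CC(=O)OC(C)=O | starting material
17 | 6-(3-acetyl-2,4,6-trihydroxyphenyl)-5,7,4'-tri-O-benzylapigenin | CC(=O)c1c(O)cc(O)c(-c2c(OCc3ccccc3)cc3oc(-c4ccc(OCc5ccccc5)cc4)cc(=O)c3c2OCc2ccccc2)c1O | intermediate
18 | 6-(3-acetyl-4,6-dibenzyloxy-2-hydroxyphenyl)-5,7,4'-tri-O-benzylapigenin | CC(=O)c1c(OCc2ccccc2)cc(OCc2ccccc2)c(-c2c(OCc3ccccc3)cc3oc(-c4ccc(OCc5ccccc5)cc4)cc(=O)c3c2OCc2ccccc2)c1O | intermediate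
19 | 4-methoxybenzoyl chloride | COc1ccc(C(=O)Cl)cc1 | starting material
20 | 6-{4,6-dibenzyloxy-2-hydroxy-3-[3-(4-methoxyphenyl)-3-oxopropanoyl]phenyl}-5,7,4'-tri-O-benzylapigenin | COc1ccc(C(=O)CC(=O)c2c(OCc3ccccc3)cc(OCc3ccccc3)c(-c3c(OCc4ccccc4)cc4oc(-c5ccc(OCc6ccccc6)cc5)cc(=O)c4c3OCc3ccccc3)c2O)cc1 | intermediate
21 | 5,7,4',5'',7''-penta-O-benzyl-4'''-O-methylagathisflavone | COc1ccc(-c2cc(=O)c3c(OCc4ccccc4)cc(OCc4ccccc4)c(-c4c(OCc5ccccc5)cc5oc(-c6ccc(OCc7ccccc7)cc6)cc(=O)c5c4OCc4ccccc4)c3o2)cc1 | intermediate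
22 | 4'''-O-methylagathisflavone, 8-[5,7-dihydroxy-2-(4-hydroxyphenyl)-4-oxochromen-6-yl]-5,7-dihydroxy-2-(4-methoxyphenyl)chromen-4-one | COc1ccc(-c2cc(=O)c3c(O)cc(O)c(-c4c(O)cc5oc(-c6ccc(O)cc6)cc(=O)c5c4O)c3o2)cc1 | target

Total step count: 13. Longest linear sequence: 13 steps (1 → 22); the route is fully linear.

Steps most likely to fail

Risk 1, step 8. Deprotonation at C2 may turn the ester into an unreactive enolate so that closure stalls. Acylation on the C5 enolate oxygen may also overtake attack by the crowded benzylic carbon.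
- The fallback sets out from 13 and masks the C3 oxygen before the same C6–C1 bond is made.
- DBU in hot toluene should lactonise 13 to the 4-hydroxy-2-pyranone F1, the usual fate of 3,5-dioxo esters.
- Mitsunobu etherification (BnOH, PPh3, DIAD, THF) should give the 4-benzyloxy-2-pyranone F2.
- BnONa in BnOH–THF at reflux makes any alkoxy exchange degenerate and should open the lactone to the benzyl (E)-3-benzyloxy-5-oxohex-2-enoate F3.
- F3 has no acidic C2–H and holds C1 and C4 cis on the double bond. It should close in the flask by Claisen condensation to the phloroglucinol monobenzyl ether F4. This follows the known conversion of 4-alkoxy-6-alkyl-2-pyranones into 5-alkoxyresorcinols.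
- Acetylation as in step 9 gives the acetophenone F5, in which the acetyl group has only one hydroxyl neighbour.
- Benzylation of the unchelated hydroxyl (BnBr, K2CO3, DMF) comes back to the route at 18.

Risk 2, step 9. The Lewis acid bound to the C4 carbonyl may strip the benzyl group from O5, and a second acetylation may follow the first.
- The fallback sets out from 15 and brings in the carbonyl carbon without a Lewis acid.
- Vilsmeier–Haack formylation (POCl3, DMF, MeCN, 0 °C → rt, then H2O), well known for phloroglucinol itself, should give the trihydroxybenzaldehyde F6.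
- Dibenzylation as in step 10 gives the 2-hydroxy-4,6-dibenzyloxybenzaldehyde F7.
- MeMgBr (2.2 equiv, THF, −78 °C) adds to the aldehyde faster than to the flavone and gives the racemic carbinol F8.
- MnO2 in CH2Cl2 oxidises this benzylic alcohol, which comes back to the route at 18.

Risk 3, step 10. Site selectivity between the two hydroxyls ortho to the acetyl group may be poor. Alkylation beside the axis would later close the pyranone on the wrong oxygen and shift the linkage from C8'' to C6''.
- The fallback sets out from 17 and replaces chelation control by steric exclusion.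
- i-Pr3SiCl and imidazole in DMF should silylate only the two hydroxyls that have a free CH neighbour and give the bis(triisopropylsilyl) ether F9.
- The conditions of step 11 give the diketone F10 and those of step 12 the silylated biflavone F11.
- n-Bu4NF buffered with AcOH (THF, 0 °C) frees O5'' and O7'' to give the tri-O-benzyl biflavone F12.
- Hydrogenolysis as in step 13 comes back to the route at 22.

Further compounds
F1 | step 8 | 4-hydroxy-6-[(5,7,4'-tri-O-benzylapigenin-6-yl)methyl]-2H-pyran-2-one | O=c1cc(O)cc(Cc2c(OCc3ccccc3)cc3oc(-c4ccc(OCc5ccccc5)cc4)cc(=O)c3c2OCc2ccccc2)o1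
F2 | step 8 | 4-benzyloxy-6-[(5,7,4'-tri-O-benzylapigenin-6-yl)methyl]-2H-pyran-2-one | O=c1cc(OCc2ccccc2)cc(Cc2c(OCc3ccccc3)cc3oc(-c4ccc(OCc5ccccc5)cc4)cc(=O)c3c2OCc2ccccc2)o1
F3 | step 8 | benzyl (E)-3-benzyloxy-5-oxo-6-(5,7,4'-tri-O-benzylapigenin-6-yl)hex-2-enoate (formed in the flask) | O=C(OCc1ccccc1)/C=C(/OCc1ccccc1)CC(=O)Cc1c(OCc2ccccc2)cc2oc(-c3ccc(OCc4ccccc4)cc3)cc(=O)c2c1OCc1ccccc1
F4 | step 8 | 6-(4-benzyloxy-2,6-dihydroxyphenyl)-5,7,4'-tri-O-benzylapigenin | Oc1cc(OCc2ccccc2)cc(O)c1-c1c(OCc2ccccc2)cc2oc(-c3ccc(OCc4ccccc4)cc3)cc(=O)c2c1OCc1ccccc1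
F5 | step 8 | 6-(3-acetyl-4-benzyloxy-2,6-dihydroxyphenyl)-5,7,4'-tri-O-benzylapigenin | CC(=O)c1c(OCc2ccccc2)cc(O)c(-c2c(OCc3ccccc3)cc3oc(-c4ccc(OCc5ccccc5)cc4)cc(=O)c3c2OCc2ccccc2)c1O
F6 | step 9 | 6-(3-formyl-2,4,6-trihydroxyphenyl)-5,7,4'-tri-O-benzylapigenin | O=Cc1c(O)cc(O)c(-c2c(OCc3ccccc3)cc3oc(-c4ccc(OCc5ccccc5)cc4)cc(=O)c3c2OCc2ccccc2)c1O
F7 | step 9 | 6-(4,6-dibenzyloxy-3-formyl-2-hydroxyphenyl)-5,7,4'-tri-O-benzylapigenin | O=Cc1c(OCc2ccccc2)cc(OCc2ccccc2)c(-c2c(OCc3ccccc3)cc3oc(-c4ccc(OCc5ccccc5)cc4)cc(=O)c3c2OCc2ccccc2)c1O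
F8 | step 9 | 6-[4,6-dibenzyloxy-2-hydroxy-3-(1-hydroxyethyl)phenyl]-5,7,4'-tri-O-benzylapigenin (racemic) | CC(O)c1c(OCc2ccccc2)cc(OCc2ccccc2)c(-c2c(OCc3ccccc3)cc3oc(-c4ccc(OCc5ccccc5)cc4)cc(=O)c3c2OCc2ccccc2)c1O
F9 | step 10 | 6-[3-acetyl-2-hydroxy-4,6-bis(triisopropylsilyloxy)phenyl]-5,7,4'-tri-O-benzylapigenin | CC(=O)c1c(O[Si](C(C)C)(C(C)C)C(C)C)cc(O[Si](C(C)C)(C(C)C)C(C)C)c(-c2c(OCc3ccccc3)cc3oc(-c4ccc(OCc5ccccc5)cc4)cc(=O)c3c2OCc2ccccc2)c1O
F10 | step 10 | 6-{2-hydroxy-3-[3-(4-methoxyphenyl)-3-oxopropanoyl]-4,6-bis(triisopropylsilyloxy)phenyl}-5,7,4'-tri-O-benzylapigenin | COc1ccc(C(=O)CC(=O)c2c(O[Si](C(C)C)(C(C)C)C(C)C)cc(O[Si](C(C)C)(C(C)C)C(C)C)c(-c3c(OCc4ccccc4)cc4oc(-c5ccc(OCc6ccccc6)cc5)cc(=O)c4c3OCc3ccccc3)c2O)cc1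
F11 | step 10 | 5,7,4'-tri-O-benzyl-5'',7''-bis-O-(triisopropylsilyl)-4'''-O-methylagathisflavone | COc1ccc(-c2cc(=O)c3c(O[Si](C(C)C)(C(C)C)C(C)C)cc(O[Si](C(C)C)(C(C)C)C(C)C)c(-c4c(OCc5ccccc5)cc5oc(-c6ccc(OCc7ccccc7)cc6)cc(=O)c5c4OCc4ccccc4)c3o2)cc1
F12 | step 10 | 5,7,4'-tri-O-benzyl-4'''-O-methylagathisflavone | COc1ccc(-c2cc(=O)c3c(O)cc(O)c(-c4c(OCc5ccccc5)cc5oc(-c6ccc(OCc7ccccc7)cc6)cc(=O)c5c4OCc4ccccc4)c3o2)cc1
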